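## Structural features

The target 13 is a single six-membered carbocycle, a cyclohexanone in which five of the six ring carbons carry oxygen. The numbering used throughout is C1 (quaternary tertiary carbinol bearing the exocyclic C7H2OBz), C2 (ketone), C3 (CH2), C4 (CHOH), C5 (CHOBz), C6 (CHOH). The four stereocentres C4, C5, C6 and C1 are contiguous, (1S,4R,5R,6S) in this numbering: the C1 and C6 hydroxyls are cis, the C6 hydroxyl and the C5 benzoate trans, the C5 benzoate and the C4 hydroxyl cis. In the chair with C7 equatorial, the C5 and C6 oxygens are equatorial and the C4 and C1 hydroxyls axial. Three features are fragile: the C4 hydroxyl is β to the C2 carbonyl and is lost by E1cB dehydration under base, the C1/C2 α-ketol can rearrange, and the C5 benzoate sits between two free hydroxyls and can migrate. The real difficulty is therefore the differentiation of six oxygens (one ketone, two benzoates, three free hydroxyls) with no basic step late in the route, more than the relative stereochemistry. The feature exploited is that C1 lies para to the oxygenated C4 and has oxygenated carbons on both sides, so the ring maps onto a 4-substituted 4-hydroxycyclohexa-2,5-dienone whose two enone arms become C2–C3 and C6–C5. That dienone is achiral; tying its C1 hydroxyl to one arm through a one-carbon acetal tether fixes C1, puts an oxygen on C2, leaves C3 as CH2 and C4 as a carbonyl, and keeps the other arm as an enone for C5 and C6.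

## Logic of the disconnections

13 ⇒ 12 + 2. The bond cut is C5–O, the alkyl–oxygen bond of the secondary ester. The trans relation of the C5 and C6 oxygens is what an anti opening of a C5/C6 epoxide leaves behind, and the benzoate then enters as the nucleophile, so no secondary hydroxyl has to be singled out for acylation. The gain is the loss of one ester and the merging of two carbinol centres into one epoxide. The forward step must send the carboxylate to C5 and not C6, with inversion, without dehydrating the β-hydroxy ketone or moving the new ester.

12 ⇒ 10, through 11. No skeletal bond is cut; the C2 carbonyl is returned to a carbinol (C2–H and O–H restored). The C2 oxygen enters the route as an alcohol, and placing its oxidation second to last keeps the β-hydroxy ketone and the α-ketol out of all earlier steps. The demand is to oxidise one of two secondary carbinols. Only the C2 hydroxyl belongs to a cis-1,2-diol, which is why the step runs through 11.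

10 ⇒ 9. The bond cut is C4–H. This removes the C4 stereocentre and returns the carbonyl that the desymmetrization leaves at C4. The C2 hydroxyl of 9 lies 1,3 to that carbonyl on the face from which hydride is needed. The forward step must deliver hydride intramolecularly from the C2 oxygen and leave the epoxide and the ester alone.

9 ⇒ 8. Both C–O bonds of the epoxide are cut, which removes two stereocentres and returns the surviving enone arm. The C1 and C2 hydroxyls of 8 both lie on the face where the epoxide oxygen is needed. The forward step must deliver oxygen from that face to an electron-poor alkene without base, because 8 is a β-hydroxy ketone.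

8 ⇒ 7. The two hydroxyls are tied back to the acetal carbon (two C–O bonds). Nothing is gained in complexity; this is the price of the tether that carries the asymmetric step. The forward step must cleave a robust ethylidene acetal without reversing the oxa-Michael addition.

7 ⇒ 4 + 5, through 6. The bonds cut are C2–O and the two C–O bonds of the acetal carbon. All stereocentres vanish: 4 is achiral and 5 is a two-carbon aldehyde. The forward step must distinguish two enantiotopic enone arms; the cis ring fusion follows from the tether.

4 ⇒ 3. The bond cut is C1–O of the tertiary hydroxyl, and the ring is rearomatised. The carbocycle becomes a benzene ring with the C7 ester already in place. The forward oxidation must put water on the para carbon and must not ionise the benzylic ester to a quinone methide.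

3 ⇒ 1 + 2. The bond cut is the acyl C–O bond of the C7 ester, giving two commercial compounds. The forward step must esterify the benzylic hydroxyl in the presence of the free phenol.

## Other disconnections considered

Alternative 1: The cuts are C5–C6 and C1–C2. Rabbit-muscle fructose-1,6-bisphosphate aldolase would join dihydroxyacetone phosphate A1 to (R)-2-hydroxy-4-nitrobutanal A2 to give the open-chain ketose phosphate A3. The nitronate of A3 would then add to the C1 carbonyl and close nitrocyclitol phosphate A4.
- In favour: the enzyme sets C5 and C6 absolutely and A2 brings C4. The ring and the quaternary C1 form in the same aqueous pot without protecting groups. The equatorial preference of C7 should steer C1 correctly under reversible nitroaldol conditions, and the nitro group marks C2 as the future carbonyl.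
- Against: A2 must be made enantiopure and is a labile α-hydroxy aldehyde. The Nef conversion at C2 needs a nitronate next to a tertiary carbinol, which invites retro-nitroaldol ring opening. After loss of the phosphate five hydroxyls are free, so the benzoates would have to go on C7 and on C5 alone among three secondary carbinols.
- Comparison: on structure A4 is the better intermediate, since it holds C1, C4, C5 and C6 of 13 at once, whereas 7 holds only C1 and relays the rest. On absolute control an enzyme with a fixed facial preference is at least the equal of a phosphoric acid whose sense must first be established. On mechanism the chosen plan is ahead where it matters for this target: every oxygen of 13 arrives differentiated (C7 ester in 3, C5 ester by opening 12, C2 carbonyl through 11) and no strongly basic step meets a β-hydroxy ketone. On step economy the alternative reaches the carbocycle sooner, but making A2, the Nef step, dephosphorylation and oxygen differentiation should take it past eight steps.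

Alternative 2: The cut is C1–C6. KN(SiMe3)2 and Me3SiCl would convert the (Z)-silyloxyvinyl δ-lactone A5 into its silyl ketene acetal. An Ireland–Claisen shift through a boat (the two-carbon C2–C3 tether allows nothing else) would form C1–C6, break C4–O and give cyclohexene acid A6.
- In favour: the congested bond between quaternary C1 and C6 forms intramolecularly with chirality transfer from the lactone carbinol, and C1 and C6 are set together. The three oxygens of A6 carry three different protecting groups; this is better than the chosen plan, which must find the C2 hydroxyl of 10 through its diol relationship. The C4=C5 alkene is placed for a cis-dihydroxylation anti to the C6 silyloxy group.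
- Against: C7 arrives as a carboxylic acid and must be reduced and benzoylated. The C4/C5 cis-diol would need monobenzoylation at C5. The ester enolate carries a β-silyloxy group at C2 and can eliminate before it is trapped. A5, with two stereocentres and a defined enol-ether geometry, is itself a multistep target.
- Comparison: as a stereochemical device the concerted shift is the equal of a catalytic desymmetrization and more predictable. In step and redox economy (acid to alcohol, alkene to diol, ether to ketone, three deprotections) it is clearly longer than the chosen route, and it cannot bring the C5 benzoate in as a nucleophile.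

Alternative 3: The cut is C2–C3, made as C2=C3. The second-generation Grubbs catalyst RuCl2(=CHPh)(PCy3)(H2IMes) would join the 1-ethoxyvinyl group on C1 and the vinyl group on C4 of the fructose-derived diene A7 with loss of ethylene, closing the cyclic ethyl enol ether A8.
- In favour: C4, C5 and C6 come from D-fructose with the correct absolute configuration, which is better than any catalyst-controlled step. The enol ether is a latent C2 ketone unveiled by mild acid with C3 as CH2, so the C2/C4 oxidation pattern is unambiguous; this is better than the tin-mediated selection of step 7. Ring closure by metathesis is mechanistically dependable.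
- Against: C1 would be set by adding a 1-ethoxyvinyl metal reagent to a fructose-derived ketone, with uncertain facial selectivity. An electron-rich 1,1-disubstituted enol ether next to a fully substituted carbinol is a slow metathesis partner and can trap the catalyst as a Fischer carbene. A7 needs the fructose hydroxyls differentiated one by one and a one-carbon extension at C6 of the sugar. After A8 the C7 benzyl ether must be exchanged for a benzoate and the C4/C5 cis-diol monobenzoylated at C5 (plausible, since that hydroxyl is equatorial, but not assured).
- Comparison: for C4–C6 the alternative is ahead in stereochemical security; for C1 the chosen plan is ahead, since C1 is the centre the desymmetrization is built for. The two are equal in ending with a mild, non-basic unmasking. In step economy the chiral-pool route, with protecting-group traffic before and after A8, should need roughly twice the eight steps of the chosen plan.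

Key step: step 3

Assumption: which enantiomer of the phosphoric acid delivers the required arm cannot be derived from first principles; (R)-TRIP is written and its antipode is to be taken if a first run favours the other arm. Either acetal epimer of 7 serves, because that carbon leaves in step 4.

## Route

Step 1
Reactants: 1 4-hydroxybenzyl alcohol; 2 benzoic acid
Product: 3 4-hydroxybenzyl benzoate
Conditions: PPh3 (1.2 equiv), DIAD (1.2 equiv), THF, 0 °C → rt
Reagents that add atoms: none
Why: Mitsunobu esterification; the far more acidic carboxylic acid is the species ionised and only the benzylic hydroxyl is activated as the alkoxyphosphonium, so the ester forms at the benzylic oxygen with the phenol unprotected, and the neutral medium avoids phenoxide-triggered loss of benzoate through a quinone methide.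

Step 2
Reactants: 3 4-hydroxybenzyl benzoate
Product: 4 (1-hydroxy-4-oxocyclohexa-2,5-dien-1-yl)methyl benzoate
Conditions: PhI(OAc)2 (1.1 equiv), MeCN/H2O (3:1), 0 °C
Reagents that add atoms: water, O
Why: Oxidative dearomatization of a para-substituted phenol: ligand exchange at iodine gives an aryloxy-iodane, and water attacks the para carbon as iodobenzene leaves; the product is achiral, and the primary oxygen is kept as its benzoate because a free 4-hydroxymethyl quinol would fragment to hydroquinone and formaldehyde.

Step 3
Reactants: 4 (1-hydroxy-4-oxocyclohexa-2,5-dien-1-yl)methyl benzoate; 5 acetaldehyde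
Product: 7 [(2R,3aR,7aR)-2-methyl-6-oxo-7,7a-dihydro-1,3-benzodioxol-3a(6H)-yl]methyl benzoate, via hemiacetal 6 (not isolated)
Conditions: (R)-TRIP (10 mol %), MeCHO (5 equiv), 4 Å MS, toluene, 0 °C → rt, sealed flask
Reagents that add atoms: none
Why: The phosphoric acid hydrogen-bonds acetaldehyde and the tertiary C1 hydroxyl of 4 adds reversibly to give hemiacetal 6. The catalyst then holds 6 in a bifunctional array, its P=O oxygen accepting the hemiacetal O–H and its P–OH donating to the dienone carbonyl, and the hemiacetal oxygen adds to the β-carbon of one enone arm (oxa-Michael), after which the enol tautomerises to the C4 ketone. The closest known reaction type is the chiral Brønsted-acid-catalysed acetalization/oxa-Michael desymmetrization of para-quinols and para-peroxyquinols with aldehydes. The one ring closed is the 1,3-dioxolane, by 5-exo-trig attack of oxygen on C2; a one-carbon O–C–O tether can reach only the face that carries the C1 oxygen, so the fusion is necessarily cis. C1 becomes stereogenic through the catalyst's choice between the two enantiotopic arms, C2 follows from C1 through the cis fusion, and the acetal carbon is fixed by whichever hemiacetal enantiomer the chiral pocket accepts (irrelevant, since it is removed in step 4). The selectivity needed is enantiotopic-group discrimination only; the substrate secures the rest, because its sole nucleophile is the C1 hydroxyl, the two arms are otherwise identical, and after one addition no tethered nucleophile is left for the second enone. The C7 benzoate is a spectator, and excess acetaldehyde in a closed vessel keeps the hemiacetal equilibrium supplied.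

Step 4
Reactants: 7 [(2R,3aR,7aR)-2-methyl-6-oxo-7,7a-dihydro-1,3-benzodioxol-3a(6H)-yl]methyl benzoate
Product: 8 [(1R,6R)-1,6-dihydroxy-4-oxocyclohex-2-en-1-yl]methyl benzoate
Conditions: BCl3 (1 M in CH2Cl2, 2 equiv), CH2Cl2, −78 → −40 °C; then H2O/THF, 0 °C
Reagents that add atoms: none
Why: Lewis-acid cleavage of a cyclic acetal: BCl3 ionises the electron-poor ethylidene acetal at low temperature and the aqueous quench completes the hydrolysis to the cis-diol and acetaldehyde; at −78 °C the ketone is not enolised, so the retro-oxa-Michael that warm protic acid could cause is avoided, and C1 and C2 are not touched.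

Step 5
Reactants: 8 [(1R,6R)-1,6-dihydroxy-4-oxocyclohex-2-en-1-yl]methyl benzoate
Product: 9 [(1S,2R,3R,6R)-2,3-dihydroxy-5-oxo-7-oxabicyclo[4.1.0]heptan-2-yl]methyl benzoate
Conditions: Ti(OiPr)4 (1.2 equiv), t-BuOOH (2 equiv, decane), 4 Å MS, CH2Cl2, −20 °C
Reagents that add atoms: tert-butyl hydroperoxide, CC(C)(C)OO
Why: Hydroxyl-directed epoxidation of an allylic alcohol (here a γ-hydroxy enone): the C1/C2 cis-diol binds titanium on one face and the titanium-bound peroxide is delivered intramolecularly to C5=C6 from that face, so the epoxide oxygen is syn to the C1 hydroxyl; the non-basic medium spares the β-hydroxy ketone, which an alkaline Weitz–Scheffer protocol could dehydrate back to 4.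

Step 6
Reactants: 9 [(1S,2R,3R,6R)-2,3-dihydroxy-5-oxo-7-oxabicyclo[4.1.0]heptan-2-yl]methyl benzoate
Product: 10 [(1S,2R,3R,5R,6S)-2,3,5-trihydroxy-7-oxabicyclo[4.1.0]heptan-2-yl]methyl benzoate
Conditions: Me4NBH(OAc)3 (5 equiv), MeCN/AcOH (1:1), −30 → 0 °C
Reagents that add atoms: none
Why: Evans–Saksena reduction: the C2 hydroxyl (pseudoaxial in the reactive half-chair) exchanges onto boron and the alkoxyborohydride delivers hydride to the face of the C4 carbonyl on which the C2 oxygen sits, so the new C4 hydroxyl is 1,3-anti to the C2 hydroxyl, that is (R) at C4; the reagent is too weak to reduce the ketone intermolecularly or to touch the ester, and the cold acetic acid medium spares the epoxide.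

Step 7
Reactants: 10 [(1S,2R,3R,5R,6S)-2,3,5-trihydroxy-7-oxabicyclo[4.1.0]heptan-2-yl]methyl benzoate
Product: 12 [(1S,2S,5R,6S)-2,5-dihydroxy-3-oxo-7-oxabicyclo[4.1.0]heptan-2-yl]methyl benzoate, via stannylene acetal 11 (not isolated)
Conditions: Bu2SnO (1.1 equiv), MeOH, reflux, then evaporate; NBS (1.05 equiv), CH2Cl2, 0 °C → rt
Reagents that add atoms: dibutyltin oxide, CCCC[Sn](=O)CCCC (its atoms are carried by 11 only; between 10 and 12 only hydrogen changes)
Why: Tin-acetal-mediated oxidation of a vicinal diol to an α-ketol (brominolysis of a stannylene acetal): only the C1/C2 cis-1,2-diol can form the five-membered dibutylstannylene 11, and NBS oxidises its activated secondary Sn–O–C2–H unit to the ketone while the isolated C4 hydroxyl and the tertiary C1 oxygen stay as they are; no stereocentre is created and quaternary C1 cannot epimerise.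

Step 8
Reactants: 12 [(1S,2S,5R,6S)-2,5-dihydroxy-3-oxo-7-oxabicyclo[4.1.0]heptan-2-yl]methyl benzoate; 2 benzoic acid
Product: 13 [(1S,2S,3R,4R)-3-(benzoyloxy)-1,2,4-trihydroxy-6-oxocyclohexyl]methyl benzoate
Conditions: PhCO2H (3 equiv), Ti(OiPr)4 (1.5 equiv), CH2Cl2, 0 °C → rt; aq. tartaric acid work-up
Reagents that add atoms: none
Why: Titanium-assisted opening of a 2,3-epoxy alcohol by a carboxylic acid: the cis C1 hydroxyl and the epoxide oxygen chelate titanium and benzoate attacks the distal carbon C5, which is also the less hindered one because C6 is neopentyl next to quaternary C1; SN2 inversion puts the benzoate on the face opposite the epoxide, cis to the C4 hydroxyl and trans to the C6 hydroxyl (released with retention), which is the (4R,5R,6S) array of 13, under non-basic conditions.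

## Compound list

1 | 4-hydroxybenzyl alcohol | OCc1ccc(O)cc1 | starting material
2 | benzoic acid | O=C(O)c1ccccc1 | starting material
3 | 4-hydroxybenzyl benzoate | O=C(OCc1ccc(O)cc1)c1ccccc1 | intermediate
4 | (1-hydroxy-4-oxocyclohexa-2,5-dien-1-yl)methyl benzoate (achiral para-quinol) | O=C(OCC1(O)C=CC(=O)C=C1)c1ccccc1 | intermediate
5 | acetaldehyde | CC=O | starting material
6 | {1-[(1R)-1-hydroxyethoxy]-4-oxocyclohexa-2,5-dien-1-yl}methyl benzoate (hemiacetal at the C1 oxygen) | O=C(OCC1(O[C@H](C)O)C=CC(=O)C=C1)c1ccccc1 | intermediate (not isolated)
7 | [(2R,3aR,7aR)-2-methyl-6-oxo-7,7a-dihydro-1,3-benzodioxol-3a(6H)-yl]methyl benzoate (cis-fused dioxolane enone; C1–O and C2–O on the same face) | O=C(OC[C@@]1(O[C@H](C)O2)[C@H]2CC(=O)C=C1)c1ccccc1 | intermediate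
8 | [(1R,6R)-1,6-dihydroxy-4-oxocyclohex-2-en-1-yl]methyl benzoate (C1/C2 cis-diol, C4 ketone, C5=C6) | O=C(OC[C@@]1(O)[C@H](O)CC(=O)C=C1)c1ccccc1 | intermediate
9 | [(1S,2R,3R,6R)-2,3-dihydroxy-5-oxo-7-oxabicyclo[4.1.0]heptan-2-yl]methyl benzoate (C5/C6 epoxide syn to the C1 hydroxyl) | O=C(OC[C@@]1(O)[C@H](O)CC(=O)[C@@H]2O[C@H]12)c1ccccc1 | intermediate
10 | [(1S,2R,3R,5R,6S)-2,3,5-trihydroxy-7-oxabicyclo[4.1.0]heptan-2-yl]methyl benzoate (C4 hydroxyl trans to the C2 hydroxyl and to the epoxide) | O=C(OC[C@@]1(O)[C@H](O)C[C@@H](O)[C@@H]2O[C@H]12)c1ccccc1 | intermediate
11 | 2,2-dibutyl-1,3,2-dioxastannolane spanning the C1 and C2 oxygens of 10 (C4 hydroxyl free, epoxide intact) | O=C(OC[C@@]1(O[Sn](CCCC)(CCCC)O3)[C@H]3C[C@@H](O)[C@@H]2O[C@H]12)c1ccccc1 | intermediate (not isolated)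
12 | [(1S,2S,5R,6S)-2,5-dihydroxy-3-oxo-7-oxabicyclo[4.1.0]heptan-2-yl]methyl benzoate (C2 ketone, C4 hydroxyl, C5/C6 epoxide) | O=C(OC[C@@]1(O)C(=O)C[C@@H](O)[C@@H]2O[C@H]12)c1ccccc1 | intermediate
13 | [(1S,2S,3R,4R)-3-(benzoyloxy)-1,2,4-trihydroxy-6-oxocyclohexyl]methyl benzoate | O=C(OC[C@@]1(O)C(=O)C[C@@H](O)[C@@H](OC(=O)c2ccccc2)[C@@H]1O)c1ccccc1 | target

## Step count and least certain steps

Total step count: 8. Longest linear sequence: 8 steps (1 to 13), with no protecting-group step after the acetal is removed.

Step 3 (key step). The likely failure is poor discrimination between the two enone arms, because the small, unhindered acetaldehyde gives a loosely organised catalyst–hemiacetal pair, together with slow erosion by retro-oxa-Michael and loss of aldehyde to oligomerisation. Fallback, from 4 and rejoining at 8: a boron tether replaces the carbon tether. PhB(OH)2 and a cinchona-derived tertiary-amine thiourea (toluene, rt) would give the boronate hemiester of the C1 hydroxyl, whose B–OH oxygen adds to C2 under bifunctional catalysis to give the cis-fused cyclic phenylboronate F1. Exchange with pinacol (CH2Cl2, rt) would release 8 directly, which also makes step 4 unnecessary.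

Step 4. The likely failure is reversal of the oxa-Michael addition through Lewis-acid-promoted enolisation (returning achiral 4), or incomplete cleavage of the robust ethylidene acetal. Fallback, from 7 and rejoining at 8: remove the carbonyl before the acetal. Luche reduction (NaBH4, CeCl3·7H2O, MeOH, −78 °C) would give the allylic alcohol F2 (either C4 epimer serves). With no ketone left, forcing aqueous acid (TFA/H2O, rt to 40 °C) can hydrolyse the acetal to the allylic triol F3 without retro-Michael. MnO2 (CH2Cl2, rt, short contact) would then reoxidise only the allylic C4 hydroxyl to give 8.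

Step 5. The likely failure is slow oxygen transfer to the electron-poor C5=C6 bond, allowing undirected attack from the other face or retro-aldol or dehydration of the β-hydroxy ketone on titanium. Fallback, from 8 and rejoining at 10: reduce first and epoxidise an ordinary alkene. Me4NBH(OAc)3 (MeCN/AcOH, −30 °C), directed by the C2 hydroxyl, would give the allylic triol F4 with the C4 hydroxyl trans to C2–OH. TBSCl/imidazole (DMF) would silylate the two secondary hydroxyls to give the 2,4-bis-O-TBS ether F5. mCPBA (NaHCO3, CH2Cl2, 0 °C), directed by the free tertiary C1 hydroxyl (Henbest) and blocked on the other face by the C4 silyl ether, would give the syn epoxide F6. TBAF buffered with AcOH (THF) would then give 10.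

Step 7. The likely failure is loss of chemoselectivity (oxidation at C4 as well or instead), Payne-type epoxide migration while the tin acetal forms in hot methanol, or bromide opening of the epoxide. Fallback, from 10 and rejoining at 12: protect instead of select. TBSCl/imidazole (DMF, 0 °C, 1.05 equiv) should silylate the less hindered C4 hydroxyl (C2–OH is flanked by quaternary C1) to give the 4-O-TBS ether F7. Dess–Martin periodinane (NaHCO3, CH2Cl2) would oxidise the one remaining secondary hydroxyl to give the ketone F8. HF·pyridine buffered with pyridine (THF, 0 °C) would return 12.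

Step 8. The likely failure is migration of the new C5 benzoate to the cis C4 oxygen through a titanium alkoxide, dehydration of the β-hydroxy ketone on the Lewis acid, or competing attack at C6. Fallback, from 12 and rejoining at 13: cap the C4 hydroxyl before the opening. TESOTf/2,6-lutidine (CH2Cl2, −78 °C) would silylate the only secondary hydroxyl to give the 4-O-TES ether F9. The same PhCO2H/Ti(OiPr)4 opening, now without a free C4 oxygen to accept the acyl group or to leave, would give the 4-O-TES ether F10 of the target; the cost is more hindrance beside C5. HF·pyridine/pyridine (THF, 0 °C) would then give 13 as the last, mildly acidic step.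

## Further compounds

F1 | step 3 | [(3aR,7aR)-6-oxo-2-phenyl-7,7a-dihydro-1,3,2-benzodioxaborol-3a(6H)-yl]methyl benzoate (cyclic phenylboronate of 8) | O=C(OC[C@@]1(OB(c3ccccc3)O2)[C@H]2CC(=O)C=C1)c1ccccc1
F2 | step 4 | C4 allylic alcohol of 7 (C4 hydroxyl drawn cis to the acetal oxygens; the C4 epimer serves equally) | O=C(OC[C@@]1(O[C@H](C)O2)[C@H]2C[C@H](O)C=C1)c1ccccc1
F3 | step 4 | (1,4,6-trihydroxycyclohex-2-en-1-yl)methyl benzoate with the C4 hydroxyl cis to the C1/C2 hydroxyls (C4 epimer of F4) | O=C(OC[C@@]1(O)[C@H](O)C[C@H](O)C=C1)c1ccccc1
F4 | step 5 | (1,4,6-trihydroxycyclohex-2-en-1-yl)methyl benzoate with the C4 hydroxyl trans to the C2 hydroxyl | O=C(OC[C@@]1(O)[C@H](O)C[C@@H](O)C=C1)c1ccccc1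
F5 | step 5 | 2,4-bis-O-(tert-butyldimethylsilyl) ether of F4 (ring numbering of the text) | O=C(OC[C@@]1(O)[C@H](O[Si](C)(C)C(C)(C)C)C[C@@H](O[Si](C)(C)C(C)(C)C)C=C1)c1ccccc1
F6 | step 5 | 2,4-bis-O-(tert-butyldimethylsilyl) ether of 10 | O=C(OC[C@@]1(O)[C@H](O[Si](C)(C)C(C)(C)C)C[C@@H](O[Si](C)(C)C(C)(C)C)[C@@H]2O[C@H]12)c1ccccc1
F7 | step 7 | 4-O-(tert-butyldimethylsilyl) ether of 10 | O=C(OC[C@@]1(O)[C@H](O)C[C@@H](O[Si](C)(C)C(C)(C)C)[C@@H]2O[C@H]12)c1ccccc1
F8 | step 7 | 4-O-(tert-butyldimethylsilyl) ether of 12 | O=C(OC[C@@]1(O)C(=O)C[C@@H](O[Si](C)(C)C(C)(C)C)[C@@H]2O[C@H]12)c1ccccc1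
F9 | step 8 | 4-O-(triethylsilyl) ether of 12 | O=C(OC[C@@]1(O)C(=O)C[C@@H](O[Si](CC)(CC)CC)[C@@H]2O[C@H]12)c1ccccc1
F10 | step 8 | 4-O-(triethylsilyl) ether of 13 | O=C(OC[C@@]1(O)C(=O)C[C@@H](O[Si](CC)(CC)CC)[C@@H](OC(=O)c2ccccc2)[C@@H]1O)c1ccccc1
A1 | alternative 1 | dihydroxyacetone phosphate | OCC(=O)COP(O)(O)=O
A2 | alternative 1 | (R)-2-hydroxy-4-nitrobutanal | O=C[C@H](O)CC[N+](=O)[O-]
A3 | alternative 1 | 6,7-dideoxy-7-nitro-D-arabino-hept-2-ulose 1-phosphate (open-chain aldol adduct) | OP(O)(=O)OCC(=O)[C@@H](O)[C@H](O)[C@H](O)CC[N+](=O)[O-]
A4 | alternative 1 | nitrocyclitol phosphate (C2 nitro, C1 tertiary carbinol, C7 phosphate) | OP(O)(=O)OC[C@@]1(O)[C@H]([N+](=O)[O-])C[C@@H](O)[C@@H](O)[C@@H]1O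
A5 | alternative 2 | 3-(benzyloxy)-6-[(Z)-2-(tert-butyldimethylsilyloxy)ethenyl]-4-(triethylsilyloxy)oxan-2-one, 4,6-trans (either C3 epimer serves; one is drawn) | O=C1[C@H](OCc2ccccc2)[C@@H](O[Si](CC)(CC)CC)C[C@@H](O1)/C=C\O[Si](C)(C)C(C)(C)C
A6 | alternative 2 | 1-benzyloxy-6-(tert-butyldimethylsilyloxy)-2-(triethylsilyloxy)cyclohex-4-ene-1-carboxylic acid | OC(=O)[C@@]1(OCc2ccccc2)[C@@H](O[Si](CC)(CC)CC)CC=C[C@@H]1O[Si](C)(C)C(C)(C)C
A7 | alternative 3 | fructose-derived diene: 1-ethoxyvinyl tertiary carbinol at C1 and vinyl group on C4 (C7 benzyl ether, C6 TBS ether, C4/C5 acetonide) | C=C(OCC)[C@](O)(COCc1ccccc1)[C@@H](O[Si](C)(C)C(C)(C)C)[C@@H]1OC(C)(C)O[C@@H]1C=C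
A8 | alternative 3 | cyclic ethyl enol ether of the protected target ketone | c1ccccc1COC[C@@]2(O)C(OCC)=C[C@H]3OC(C)(C)O[C@H]3[C@@H]2O[Si](C)(C)C(C)(C)C
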